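**Retrosynthetic overview**

- The target: upper unit (rings A, C, B) 2R,3R,4S all-cis, lower unit (rings D, F, E) 2R,3R, galloyl ring G on the lower O3.
- Target ⇐ hydrogenolysis of its dodecabenzyl ether ⇐ site-selective galloylation of the less hindered ring F carbinol of a bis-cis diol.
- Both cis carbinols ⇐ hydride reduction of a bis(flavan-3-one) ⇐ oxidation of the 2,3-trans diol from double hydroboration of a bis(2H-chromene); the hydroboration also sets C4 (aryl groups on C2 and C4 cis).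
- Key step: pyran rings F and C are closed together by a double gold-catalysed 6-endo hydroarylation of a bis(aryl propargyl ether); the interflavan C4–C8 bond is already present as an aryl–alkyne bond.
- The diyne ⇐ benzylated aldehydes and phenols by two catalytic asymmetric alkynylations and two Mitsunobu inversions (C2 of each unit); rings A, B, D, E, G are bought, rings F and C form in step 7.

Assumption: the benzyl-protected aldehydes, phenol and benzoic acid used below and the silylacetylene are bought as catalogue compounds.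

**Step 1**
Reactants: 1 3,4,5-tris(benzyloxy)benzaldehyde; 2 ethynyl(triisopropyl)silane
Product: 3 (1S)-1-[3,4,5-tris(benzyloxy)phenyl]-3-(triisopropylsilyl)prop-2-yn-1-ol
Conditions: (R,R)-ProPhenol (10 mol %), ZnMe2, Ph3PO (20 mol %), toluene, 4 °C; aq. NH4Cl
Reagents that add atoms: none
Why: The zinc acetylide from 2 adds to one aldehyde face inside the chiral dinuclear zinc–ProPhenol pocket (Trost asymmetric alkynylation), which sets the (S)-carbinol; the sense is checked by Mosher analysis and the antipodal ligand is used if it is opposite.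

**Step 2**
Reactants: 3 (1S)-1-[3,4,5-tris(benzyloxy)phenyl]-3-(triisopropylsilyl)prop-2-yn-1-ol; 4 2,4-bis(benzyloxy)-6-hydroxybenzaldehyde
Product: 5 2,4-bis(benzyloxy)-6-({(1R)-1-[3,4,5-tris(benzyloxy)phenyl]-3-(triisopropylsilyl)prop-2-yn-1-yl}oxy)benzaldehyde
Conditions: PPh3, DIAD, toluene, −20 → 0 °C
Reagents that add atoms: none
Why: Mitsunobu etherification, in which the acidic chelated phenol of 4 displaces the alkoxyphosphonium of 3 by SN2 with inversion, gives the (R)-ether that is the future O1–C2 bond of ring F; low temperature and a non-polar solvent suppress ionisation.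

**Step 3**
Reactants: 5 2,4-bis(benzyloxy)-6-({(1R)-1-[3,4,5-tris(benzyloxy)phenyl]-3-(triisopropylsilyl)prop-2-yn-1-yl}oxy)benzaldehyde
Product: 6 1,5-bis(benzyloxy)-2-ethynyl-3-({(1R)-1-[3,4,5-tris(benzyloxy)phenyl]-3-(triisopropylsilyl)prop-2-yn-1-yl}oxy)benzene
Conditions: dimethyl (1-diazo-2-oxopropyl)phosphonate, K2CO3, MeOH/THF, 0 °C → rt
Reagents that add atoms: dimethyl (1-diazo-2-oxopropyl)phosphonate, CC(=O)C(=[N+]=[N-])P(=O)(OC)OC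
Why: Ohira–Bestmann (Seyferth–Gilbert) homologation converts the aldehyde into a terminal alkyne under mild carbonate conditions that leave the silylalkyne and the ether stereocentre untouched.

**Step 4**
Reactants: 6 1,5-bis(benzyloxy)-2-ethynyl-3-({(1R)-1-[3,4,5-tris(benzyloxy)phenyl]-3-(triisopropylsilyl)prop-2-yn-1-yl}oxy)benzene; 7 3,4-bis(benzyloxy)benzaldehyde
Product: 8 (1S)-1-[3,4-bis(benzyloxy)phenyl]-3-[2,4-bis(benzyloxy)-6-({(1R)-1-[3,4,5-tris(benzyloxy)phenyl]-3-(triisopropylsilyl)prop-2-yn-1-yl}oxy)phenyl]prop-2-yn-1-ol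
Conditions: (R,R)-ProPhenol (20 mol %), ZnMe2, Ph3PO, toluene, 4 °C; aq. NH4Cl
Reagents that add atoms: none
Why: A second ProPhenol–zinc asymmetric alkynylation (catalyst control as in step 1) joins the aryl alkyne to the ring B aldehyde and sets the (S)-carbinol that becomes C2 of the upper unit.

**Step 5**
Reactants: 8 (1S)-1-[3,4-bis(benzyloxy)phenyl]-3-[2,4-bis(benzyloxy)-6-({(1R)-1-[3,4,5-tris(benzyloxy)phenyl]-3-(triisopropylsilyl)prop-2-yn-1-yl}oxy)phenyl]prop-2-yn-1-ol; 9 3,5-bis(benzyloxy)phenol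
Product: 10 1,5-bis(benzyloxy)-2-{(3R)-3-[3,4-bis(benzyloxy)phenyl]-3-[3,5-bis(benzyloxy)phenoxy]prop-1-yn-1-yl}-3-({(1R)-1-[3,4,5-tris(benzyloxy)phenyl]-3-(triisopropylsilyl)prop-2-yn-1-yl}oxy)benzene
Conditions: PPh3, DIAD, toluene, −20 °C
Reagents that add atoms: none
Why: Mitsunobu etherification with SN2 inversion puts the ring A phenol on the propargylic carbon and gives the (R)-ether, i.e. the O1–C2 bond of ring C with the final C2 configuration.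

**Step 6**
Reactants: 10 1,5-bis(benzyloxy)-2-{(3R)-3-[3,4-bis(benzyloxy)phenyl]-3-[3,5-bis(benzyloxy)phenoxy]prop-1-yn-1-yl}-3-({(1R)-1-[3,4,5-tris(benzyloxy)phenyl]-3-(triisopropylsilyl)prop-2-yn-1-yl}oxy)benzene
Product: 11 1,5-bis(benzyloxy)-2-{(3R)-3-[3,4-bis(benzyloxy)phenyl]-3-[3,5-bis(benzyloxy)phenoxy]prop-1-yn-1-yl}-3-({(1S)-1-[3,4,5-tris(benzyloxy)phenyl]prop-2-yn-1-yl}oxy)benzene (same geometry; the descriptor changes by CIP only)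
Conditions: Bu4NF, THF, 0 °C; aq. NH4Cl
Reagents that add atoms: none
Why: Fluoride-induced protodesilylation of the alkynylsilane frees the terminal alkyne without touching the benzyl ethers or the two stereocentres.

**Step 7 (key step)**
Reactants: 11 1,5-bis(benzyloxy)-2-{(3R)-3-[3,4-bis(benzyloxy)phenyl]-3-[3,5-bis(benzyloxy)phenoxy]prop-1-yn-1-yl}-3-({(1S)-1-[3,4,5-tris(benzyloxy)phenyl]prop-2-yn-1-yl}oxy)benzene
Product: 13 (2S)-5,7-bis(benzyloxy)-2-[3,4-bis(benzyloxy)phenyl]-4-{(2S)-5,7-bis(benzyloxy)-2-[3,4,5-tris(benzyloxy)phenyl]-2H-chromen-8-yl}-2H-chromene, via lower-ring monocyclised chromene 12 (not isolated)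
Conditions: [(2-biphenylyl)(tBu)2P]Au(NCMe)SbF6 (5 mol %), CH2Cl2, rt, dark
Reagents that add atoms: none
Why: Cationic monovalent gold activates each alkyne as a π-acid and the flanking electron-rich aryl ether attacks 6-endo-dig at the distal alkyne carbon (intramolecular alkyne hydroarylation, known for aryl propargyl ethers giving 2H-chromenes), so rings F and C close in one flask with no bond to either stereocentre broken.

**Step 8**
Reactants: 13 (2S)-5,7-bis(benzyloxy)-2-[3,4-bis(benzyloxy)phenyl]-4-{(2S)-5,7-bis(benzyloxy)-2-[3,4,5-tris(benzyloxy)phenyl]-2H-chromen-8-yl}-2H-chromene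
Product: 15 (2R,3S,4S)-5,7-bis(benzyloxy)-2-[3,4-bis(benzyloxy)phenyl]-4-{(2R,3S)-5,7-bis(benzyloxy)-3-hydroxy-2-[3,4,5-tris(benzyloxy)phenyl]chroman-8-yl}chroman-3-ol, via bis(alkylborane) 14 (not isolated)
Conditions: BH3·SMe2, THF, 0 °C → rt; then NaOH, H2O2, 0 °C
Reagents that add atoms: hydrogen peroxide, OO; borane–dimethyl sulfide, B.CSC (boron is held only in 14)
Why: Hydroboration–oxidation adds boron to C3 and hydrogen to the benzylic C4, syn and from the face opposite the C2 aryl group of each chromene, so oxidation with retention gives both 2,3-trans alcohols and fixes the upper C4 as 4S with the aryl groups on C2 and C4 cis.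

**Step 9**
Reactants: 15 (2R,3S,4S)-5,7-bis(benzyloxy)-2-[3,4-bis(benzyloxy)phenyl]-4-{(2R,3S)-5,7-bis(benzyloxy)-3-hydroxy-2-[3,4,5-tris(benzyloxy)phenyl]chroman-8-yl}chroman-3-ol
Product: 16 (2R,4S)-5,7-bis(benzyloxy)-2-[3,4-bis(benzyloxy)phenyl]-4-{(2R)-5,7-bis(benzyloxy)-3-oxo-2-[3,4,5-tris(benzyloxy)phenyl]chroman-8-yl}chroman-3-one
Conditions: Dess–Martin periodinane, NaHCO3, CH2Cl2, 0 °C → rt
Reagents that add atoms: none
Why: Dess–Martin oxidation converts both secondary alcohols into ketones under buffered, non-enolising conditions, so C2, C4 and C2 of the lower unit keep their configuration.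

**Step 10**
Reactants: 16 (2R,4S)-5,7-bis(benzyloxy)-2-[3,4-bis(benzyloxy)phenyl]-4-{(2R)-5,7-bis(benzyloxy)-3-oxo-2-[3,4,5-tris(benzyloxy)phenyl]chroman-8-yl}chroman-3-one
Product: 17 (2R,3R,4S)-5,7-bis(benzyloxy)-2-[3,4-bis(benzyloxy)phenyl]-4-{(2R,3R)-5,7-bis(benzyloxy)-3-hydroxy-2-[3,4,5-tris(benzyloxy)phenyl]chroman-8-yl}chroman-3-ol
Conditions: LiBH(sec-Bu)3, THF, −78 °C; aq. NH4Cl
Reagents that add atoms: none
Why: The bulky hydride attacks each flavan-3-one equatorially on the face opposite the aryl substituents (in ring C both aryl groups lie on one face), which gives the axial 2,3-cis alcohols and the all-cis C2/C3/C4 triad of the upper unit (substrate-controlled reduction, as in the catechin-to-epicatechin inversion).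

**Step 11**
Reactants: 17 (2R,3R,4S)-5,7-bis(benzyloxy)-2-[3,4-bis(benzyloxy)phenyl]-4-{(2R,3R)-5,7-bis(benzyloxy)-3-hydroxy-2-[3,4,5-tris(benzyloxy)phenyl]chroman-8-yl}chroman-3-ol; 18 3,4,5-tris(benzyloxy)benzoic acid
Product: 19 (2R,3R)-5,7-bis(benzyloxy)-8-{(2R,3R,4S)-5,7-bis(benzyloxy)-2-[3,4-bis(benzyloxy)phenyl]-3-hydroxychroman-4-yl}-2-[3,4,5-tris(benzyloxy)phenyl]chroman-3-yl 3,4,5-tris(benzyloxy)benzoate
Conditions: 18 (1.05 equiv), DCC, DMAP, CH2Cl2, 0 °C → rt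
Reagents that add atoms: none
Why: Steglich esterification is site-selective because the ring F hydroxyl is flanked by one aryl-bearing carbon and a CH2, whereas the ring C hydroxyl is axial between two cis aryl-bearing carbons and acylates far more slowly.

**Step 12**
Reactants: 19 (2R,3R)-5,7-bis(benzyloxy)-8-{(2R,3R,4S)-5,7-bis(benzyloxy)-2-[3,4-bis(benzyloxy)phenyl]-3-hydroxychroman-4-yl}-2-[3,4,5-tris(benzyloxy)phenyl]chroman-3-yl 3,4,5-tris(benzyloxy)benzoate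
Product: 20 (2R,3R)-8-[(2R,3R,4S)-2-(3,4-dihydroxyphenyl)-3,5,7-trihydroxychroman-4-yl]-5,7-dihydroxy-2-(3,4,5-trihydroxyphenyl)chroman-3-yl 3,4,5-trihydroxybenzoate
Conditions: H2 (1 atm), Pd(OH)2/C, THF/MeOH, rt; filter, lyophilise
Reagents that add atoms: none
Why: Hydrogenolysis over Pd(OH)2 cleaves all twelve benzyl ethers under neutral conditions that leave the ester, the pyran C–O bonds and the five stereocentres intact.

**Compound list**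

1 | 3,4,5-tris(benzyloxy)benzaldehyde | O=Cc1cc(OCc2ccccc2)c(OCc2ccccc2)c(OCc2ccccc2)c1 | starting material
2 | ethynyl(triisopropyl)silane | C#C[Si](C(C)C)(C(C)C)C(C)C | starting material
3 | (1S)-1-[3,4,5-tris(benzyloxy)phenyl]-3-(triisopropylsilyl)prop-2-yn-1-ol | O[C@@H](c1cc(OCc2ccccc2)c(OCc2ccccc2)c(OCc2ccccc2)c1)C#C[Si](C(C)C)(C(C)C)C(C)C | intermediate
4 | 2,4-bis(benzyloxy)-6-hydroxybenzaldehyde | O=Cc1c(O)cc(OCc2ccccc2)cc1OCc1ccccc1 | starting material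
5 | 2,4-bis(benzyloxy)-6-({(1R)-1-[3,4,5-tris(benzyloxy)phenyl]-3-(triisopropylsilyl)prop-2-yn-1-yl}oxy)benzaldehyde | O=Cc1c(OCc2ccccc2)cc(OCc2ccccc2)cc1O[C@H](c1cc(OCc2ccccc2)c(OCc2ccccc2)c(OCc2ccccc2)c1)C#C[Si](C(C)C)(C(C)C)C(C)C | intermediate
6 | 1,5-bis(benzyloxy)-2-ethynyl-3-({(1R)-1-[3,4,5-tris(benzyloxy)phenyl]-3-(triisopropylsilyl)prop-2-yn-1-yl}oxy)benzene | C#Cc1c(OCc2ccccc2)cc(OCc2ccccc2)cc1O[C@H](c1cc(OCc2ccccc2)c(OCc2ccccc2)c(OCc2ccccc2)c1)C#C[Si](C(C)C)(C(C)C)C(C)C | intermediate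
7 | 3,4-bis(benzyloxy)benzaldehyde | O=Cc1ccc(OCc2ccccc2)c(OCc2ccccc2)c1 | starting material
8 | (1S)-1-[3,4-bis(benzyloxy)phenyl]-3-[2,4-bis(benzyloxy)-6-({(1R)-1-[3,4,5-tris(benzyloxy)phenyl]-3-(triisopropylsilyl)prop-2-yn-1-yl}oxy)phenyl]prop-2-yn-1-ol | O[C@@H](c1ccc(OCc2ccccc2)c(OCc2ccccc2)c1)C#Cc1c(OCc2ccccc2)cc(OCc2ccccc2)cc1O[C@H](c1cc(OCc2ccccc2)c(OCc2ccccc2)c(OCc2ccccc2)c1)C#C[Si](C(C)C)(C(C)C)C(C)C | intermediate
9 | 3,5-bis(benzyloxy)phenol | Oc1cc(OCc2ccccc2)cc(OCc2ccccc2)c1 | starting material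
10 | 1,5-bis(benzyloxy)-2-{(3R)-3-[3,4-bis(benzyloxy)phenyl]-3-[3,5-bis(benzyloxy)phenoxy]prop-1-yn-1-yl}-3-({(1R)-1-[3,4,5-tris(benzyloxy)phenyl]-3-(triisopropylsilyl)prop-2-yn-1-yl}oxy)benzene | c1c(OCc2ccccc2)cc(OCc2ccccc2)cc1O[C@H](c1ccc(OCc2ccccc2)c(OCc2ccccc2)c1)C#Cc1c(OCc2ccccc2)cc(OCc2ccccc2)cc1O[C@H](c1cc(OCc2ccccc2)c(OCc2ccccc2)c(OCc2ccccc2)c1)C#C[Si](C(C)C)(C(C)C)C(C)C | intermediate
11 | 1,5-bis(benzyloxy)-2-{(3R)-3-[3,4-bis(benzyloxy)phenyl]-3-[3,5-bis(benzyloxy)phenoxy]prop-1-yn-1-yl}-3-({(1S)-1-[3,4,5-tris(benzyloxy)phenyl]prop-2-yn-1-yl}oxy)benzene | c1c(OCc2ccccc2)cc(OCc2ccccc2)cc1O[C@H](c1ccc(OCc2ccccc2)c(OCc2ccccc2)c1)C#Cc1c(OCc2ccccc2)cc(OCc2ccccc2)cc1O[C@H](c1cc(OCc2ccccc2)c(OCc2ccccc2)c(OCc2ccccc2)c1)C#C | intermediate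
12 | lower-ring monocyclised chromene: (2S)-5,7-bis(benzyloxy)-8-{(3R)-3-[3,4-bis(benzyloxy)phenyl]-3-[3,5-bis(benzyloxy)phenoxy]prop-1-yn-1-yl}-2-[3,4,5-tris(benzyloxy)phenyl]-2H-chromene | c1c(OCc2ccccc2)cc(OCc2ccccc2)cc1O[C@H](c1ccc(OCc2ccccc2)c(OCc2ccccc2)c1)C#Cc1c(OCc3ccccc3)cc(OCc3ccccc3)c2c1O[C@H](c1cc(OCc3ccccc3)c(OCc3ccccc3)c(OCc3ccccc3)c1)C=C2 | intermediate (not isolated)
13 | (2S)-5,7-bis(benzyloxy)-2-[3,4-bis(benzyloxy)phenyl]-4-{(2S)-5,7-bis(benzyloxy)-2-[3,4,5-tris(benzyloxy)phenyl]-2H-chromen-8-yl}-2H-chromene | c1c(OCc3ccccc3)cc(OCc3ccccc3)c2c1O[C@H](c1ccc(OCc3ccccc3)c(OCc3ccccc3)c1)C=C2c1c(OCc3ccccc3)cc(OCc3ccccc3)c2c1O[C@H](c1cc(OCc3ccccc3)c(OCc3ccccc3)c(OCc3ccccc3)c1)C=C2 | intermediate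
14 | bis(alkylborane): analogue of 15 with BH2 in place of each OH (C3 of ring C and C3 of ring F), same configuration | [BH2][C@H]1Cc2c(OCc3ccccc3)cc(OCc3ccccc3)c([C@@H]3c4c(OCc5ccccc5)cc(OCc5ccccc5)cc4O[C@H](c4ccc(OCc5ccccc5)c(OCc5ccccc5)c4)[C@H]3[BH2])c2O[C@@H]1c1cc(OCc2ccccc2)c(OCc2ccccc2)c(OCc2ccccc2)c1 | intermediate (not isolated)
15 | (2R,3S,4S)-5,7-bis(benzyloxy)-2-[3,4-bis(benzyloxy)phenyl]-4-{(2R,3S)-5,7-bis(benzyloxy)-3-hydroxy-2-[3,4,5-tris(benzyloxy)phenyl]chroman-8-yl}chroman-3-ol (nona-O-benzyl catechin-(4α→8)-gallocatechin) | O[C@H]1Cc2c(OCc3ccccc3)cc(OCc3ccccc3)c([C@@H]3c4c(OCc5ccccc5)cc(OCc5ccccc5)cc4O[C@H](c4ccc(OCc5ccccc5)c(OCc5ccccc5)c4)[C@H]3O)c2O[C@@H]1c1cc(OCc2ccccc2)c(OCc2ccccc2)c(OCc2ccccc2)c1 | intermediate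
16 | (2R,4S)-5,7-bis(benzyloxy)-2-[3,4-bis(benzyloxy)phenyl]-4-{(2R)-5,7-bis(benzyloxy)-3-oxo-2-[3,4,5-tris(benzyloxy)phenyl]chroman-8-yl}chroman-3-one | O=C1Cc2c(OCc3ccccc3)cc(OCc3ccccc3)c([C@@H]3c4c(OCc5ccccc5)cc(OCc5ccccc5)cc4O[C@H](c4ccc(OCc5ccccc5)c(OCc5ccccc5)c4)C3=O)c2O[C@@H]1c1cc(OCc2ccccc2)c(OCc2ccccc2)c(OCc2ccccc2)c1 | intermediate
17 | (2R,3R,4S)-5,7-bis(benzyloxy)-2-[3,4-bis(benzyloxy)phenyl]-4-{(2R,3R)-5,7-bis(benzyloxy)-3-hydroxy-2-[3,4,5-tris(benzyloxy)phenyl]chroman-8-yl}chroman-3-ol | O[C@@H]1Cc2c(OCc3ccccc3)cc(OCc3ccccc3)c([C@@H]3c4c(OCc5ccccc5)cc(OCc5ccccc5)cc4O[C@H](c4ccc(OCc5ccccc5)c(OCc5ccccc5)c4)[C@@H]3O)c2O[C@@H]1c1cc(OCc2ccccc2)c(OCc2ccccc2)c(OCc2ccccc2)c1 | intermediate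
18 | 3,4,5-tris(benzyloxy)benzoic acid | OC(=O)c1cc(OCc2ccccc2)c(OCc2ccccc2)c(OCc2ccccc2)c1 | starting material
19 | (2R,3R)-5,7-bis(benzyloxy)-8-{(2R,3R,4S)-5,7-bis(benzyloxy)-2-[3,4-bis(benzyloxy)phenyl]-3-hydroxychroman-4-yl}-2-[3,4,5-tris(benzyloxy)phenyl]chroman-3-yl 3,4,5-tris(benzyloxy)benzoate | O=C(O[C@@H]1Cc2c(OCc3ccccc3)cc(OCc3ccccc3)c([C@@H]3c4c(OCc5ccccc5)cc(OCc5ccccc5)cc4O[C@H](c4ccc(OCc5ccccc5)c(OCc5ccccc5)c4)[C@@H]3O)c2O[C@@H]1c1cc(OCc2ccccc2)c(OCc2ccccc2)c(OCc2ccccc2)c1)c1cc(OCc2ccccc2)c(OCc2ccccc2)c(OCc2ccccc2)c1 | intermediate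
20 | (2R,3R)-8-[(2R,3R,4S)-2-(3,4-dihydroxyphenyl)-3,5,7-trihydroxychroman-4-yl]-5,7-dihydroxy-2-(3,4,5-trihydroxyphenyl)chroman-3-yl 3,4,5-trihydroxybenzoate (CNP0246304.3) | O=C(O[C@@H]1Cc2c(O)cc(O)c([C@@H]3c4c(O)cc(O)cc4O[C@H](c4ccc(O)c(O)c4)[C@@H]3O)c2O[C@@H]1c1cc(O)c(O)c(O)c1)c1cc(O)c(O)c(O)c1 | target

**Step count and risks**

Total step count: 12. Longest linear sequence: 12 steps (1 → 20; the route is linear).

The three steps most likely to fail: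

Step 7 (double hydroarylation). The gold catalyst could ionise a propargylic C–O bond and erode ee, an ortho benzyloxy group could add to the activated alkyne to give a benzofuran, or the second ring closure could stall at 12. Fallback, setting out from 11 and coming back at 13: electrophilic 6-endo iodocyclisation of both alkynes (I2, NaHCO3, MeCN, 0 °C) gives (2R)-5,7-bis(benzyloxy)-2-[3,4-bis(benzyloxy)phenyl]-3-iodo-4-{(2R)-5,7-bis(benzyloxy)-3-iodo-2-[3,4,5-tris(benzyloxy)phenyl]-2H-chromen-8-yl}-2H-chromene F2. Both vinyl iodides are then removed with Pd(PPh3)4 and Bu3SnH (toluene, rt), which gives 13.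

Step 5 (Mitsunobu on an electron-rich benzylic, propargylic alcohol). Ionisation would erode ee or give an allenyl ether by SN2' attack. Fallback, setting out from 6 (with 7) and coming back at 10: the alkynylation of step 4 is run with (S,S)-ProPhenol to give the epimeric carbinol (1R)-1-[3,4-bis(benzyloxy)phenyl]-3-[2,4-bis(benzyloxy)-6-({(1R)-1-[3,4,5-tris(benzyloxy)phenyl]-3-(triisopropylsilyl)prop-2-yn-1-yl}oxy)phenyl]prop-2-yn-1-ol F1. The ether bond is then made on the arene side, with retention at the stereocentre, by palladium-catalysed C–O coupling of F1 with bought 1-bromo-3,5-bis(benzyloxy)benzene (Pd2(dba)3, RockPhos, Cs2CO3, toluene, 60 °C), which gives 10 directly.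

Step 11 (site-selective galloylation of a diol). Some ester could form at the ring C hydroxyl or at both hydroxyls. Fallback, setting out from 16 and coming back at 19: one equivalent of LiBH(sec-Bu)3 at −78 °C reduces only the less hindered ring F ketone and gives (2R,4S)-5,7-bis(benzyloxy)-2-[3,4-bis(benzyloxy)phenyl]-4-{(2R,3R)-5,7-bis(benzyloxy)-3-hydroxy-2-[3,4,5-tris(benzyloxy)phenyl]chroman-8-yl}chroman-3-one F3. Its single hydroxyl is esterified with 18 (DCC, DMAP) to give (2R,3R)-5,7-bis(benzyloxy)-8-{(2R,4S)-5,7-bis(benzyloxy)-2-[3,4-bis(benzyloxy)phenyl]-3-oxochroman-4-yl}-2-[3,4,5-tris(benzyloxy)phenyl]chroman-3-yl 3,4,5-tris(benzyloxy)benzoate F4. A second reduction of the ring C ketone with LiBH(sec-Bu)3 at −78 °C then gives 19.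

**Further compounds**

F1 | step 5 | (1R)-1-[3,4-bis(benzyloxy)phenyl]-3-[2,4-bis(benzyloxy)-6-({(1R)-1-[3,4,5-tris(benzyloxy)phenyl]-3-(triisopropylsilyl)prop-2-yn-1-yl}oxy)phenyl]prop-2-yn-1-ol | O[C@H](c1ccc(OCc2ccccc2)c(OCc2ccccc2)c1)C#Cc1c(OCc2ccccc2)cc(OCc2ccccc2)cc1O[C@H](c1cc(OCc2ccccc2)c(OCc2ccccc2)c(OCc2ccccc2)c1)C#C[Si](C(C)C)(C(C)C)C(C)C
F2 | step 7 | (2R)-5,7-bis(benzyloxy)-2-[3,4-bis(benzyloxy)phenyl]-3-iodo-4-{(2R)-5,7-bis(benzyloxy)-3-iodo-2-[3,4,5-tris(benzyloxy)phenyl]-2H-chromen-8-yl}-2H-chromene | c1c(OCc3ccccc3)cc(OCc3ccccc3)c2c1O[C@H](c1ccc(OCc3ccccc3)c(OCc3ccccc3)c1)C(I)=C2c1c(OCc3ccccc3)cc(OCc3ccccc3)c2c1O[C@H](c1cc(OCc3ccccc3)c(OCc3ccccc3)c(OCc3ccccc3)c1)C(I)=C2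
F3 | step 11 | (2R,4S)-5,7-bis(benzyloxy)-2-[3,4-bis(benzyloxy)phenyl]-4-{(2R,3R)-5,7-bis(benzyloxy)-3-hydroxy-2-[3,4,5-tris(benzyloxy)phenyl]chroman-8-yl}chroman-3-one | O[C@@H]1Cc2c(OCc3ccccc3)cc(OCc3ccccc3)c([C@@H]3c4c(OCc5ccccc5)cc(OCc5ccccc5)cc4O[C@H](c4ccc(OCc5ccccc5)c(OCc5ccccc5)c4)C3=O)c2O[C@@H]1c1cc(OCc2ccccc2)c(OCc2ccccc2)c(OCc2ccccc2)c1
F4 | step 11 | (2R,3R)-5,7-bis(benzyloxy)-8-{(2R,4S)-5,7-bis(benzyloxy)-2-[3,4-bis(benzyloxy)phenyl]-3-oxochroman-4-yl}-2-[3,4,5-tris(benzyloxy)phenyl]chroman-3-yl 3,4,5-tris(benzyloxy)benzoate | O=C(O[C@@H]1Cc2c(OCc3ccccc3)cc(OCc3ccccc3)c([C@@H]3c4c(OCc5ccccc5)cc(OCc5ccccc5)cc4O[C@H](c4ccc(OCc5ccccc5)c(OCc5ccccc5)c4)C3=O)c2O[C@@H]1c1cc(OCc2ccccc2)c(OCc2ccccc2)c(OCc2ccccc2)c1)c1cc(OCc2ccccc2)c(OCc2ccccc2)c(OCc2ccccc2)c1
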